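**Strategy.** The bicyclo[2.2.2]octanone is opened at two bonds, C(=O)–CH2 and bridgehead CH (α to the ketone)–CHMe. This removes both bridging rings at once and leaves only ring A, the acetoxy-bearing cyclohexane. Its three contiguous carbons then carry an (E)-3-(phenylsulfonyl)allyl arm, an exocyclic methylene and a 1-(thiocarbonyloxy)ethyl arm. One tin hydride cascade (6-exo addition of the CHMe radical to the vinyl sulfone, then 6-endo addition of the α-sulfonyl radical to the methylene) forms both bonds and three stereocentres; the sulfone is the latent ketone. The step exploits the cis-1,3-diaxial arms on the two quaternary ring A carbons that flank the future bridgehead CH.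

Key step: step 19

**Remarks**
- Ring A of all monocyclic intermediates keeps the cyclohexanone numbering of 3: C1 carbonyl (later methylene) carbon, C2 quaternary carbon with methyl and the two-carbon arm, C3 silyloxy carbon, C5 methyl-bearing carbon, C6 quaternary carbon with the side chain.
- The carbinol carbon of the two-carbon arm (7–10, 15–22), the tertiary carbinol carbon of 18 and the sulfonyl-bearing carbon of 23–26 are carried as epimer mixtures; these centres are destroyed in steps 19, 15 and 23.
- Assumption: the antipodes of the oxazaborolidine (step 2) and of the bisphosphine ligand (step 10) written below are those expected to give 3 and 12; if either sense proves opposite, its mirror-image catalyst is used.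

**Route**

Step 1
Reactants: 1 2-methylcyclohexane-1,3-dione
Product: 2 2-methyl-2-(prop-2-en-1-yl)cyclohexane-1,3-dione
Conditions: allyl acetate, Pd(PPh3)4 (2 mol %), Et3N, THF, 50 °C
Reagents that add atoms: allyl acetate, C=CCOC(C)=O
Why: Tsuji–Trost allylation, in which the soft dione enolate attacks the π-allylpalladium complex at carbon and gives the quaternary carbon; no stereocentre is formed.

Step 2
Reactants: 2 2-methyl-2-(prop-2-en-1-yl)cyclohexane-1,3-dione
Product: 3 (2R,3R)-3-hydroxy-2-methyl-2-(prop-2-en-1-yl)cyclohexan-1-one (hydroxyl cis to allyl)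
Conditions: (S)-2-methyl-CBS-oxazaborolidine (20 mol %), catecholborane, toluene/CH2Cl2, −78 → −40 °C; then MeOH, aq. NaOH
Reagents that add atoms: none
Why: Corey–Bakshi–Shibata reduction used as an enantioselective desymmetrization, in which the catalyst selects one of the two enantiotopic carbonyls and hydride arrives anti to the larger allyl group, so the (R)-carbinol ends cis to allyl and the quaternary carbon becomes (R).

Step 3
Reactants: 3 (2R,3R)-3-hydroxy-2-methyl-2-(prop-2-en-1-yl)cyclohexan-1-one
Product: 4 (2R,3R)-3-[(tert-butyldimethylsilyl)oxy]-2-methyl-2-(prop-2-en-1-yl)cyclohexan-1-one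
Conditions: TBSOTf, 2,6-lutidine, CH2Cl2, 0 °C
Reagents that add atoms: tert-butyldimethylsilyl trifluoromethanesulfonate, CC(C)(C)[Si](C)(C)OS(=O)(=O)C(F)(F)F
Why: Silylation of the secondary alcohol gives an ether that should survive the enolate, cuprate and organolithium steps.

Step 4
Reactants: 4 (2R,3R)-3-[(tert-butyldimethylsilyl)oxy]-2-methyl-2-(prop-2-en-1-yl)cyclohexan-1-one
Product: 5 (2R,3R)-3-[(tert-butyldimethylsilyl)oxy]-2-methyl-2-[(E)-prop-1-en-1-yl]cyclohexan-1-one
Conditions: RuHCl(CO)(PPh3)3 (3 mol %), toluene, 80 °C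
Reagents that add atoms: none
Why: Ruthenium hydride alkene isomerization (addition/β-hydride elimination) should move the double bond one position to the more stable (E)-alkene, and the quaternary carbon stops further migration.

Step 5
Reactants: 5 (2R,3R)-3-[(tert-butyldimethylsilyl)oxy]-2-methyl-2-[(E)-prop-1-en-1-yl]cyclohexan-1-one
Product: 6 (2S,3R)-3-[(tert-butyldimethylsilyl)oxy]-2-formyl-2-methylcyclohexan-1-one (formyl cis to the silyloxy group)
Conditions: O3, CH2Cl2, −78 °C; then PPh3
Reagents that add atoms: ozone, [O-][O+]=O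
Why: Ozonolysis of the only alkene with reductive work-up should give the non-enolizable neopentyl aldehyde one carbon shorter than the allyl group.

Step 6
Reactants: 6 (2S,3R)-3-[(tert-butyldimethylsilyl)oxy]-2-formyl-2-methylcyclohexan-1-one
Product: 7 3-[(tert-butyldimethylsilyl)oxy]-2-(1-hydroxyethyl)-2-methylcyclohexan-1-one (ring configuration as in 6, both carbinol epimers)
Conditions: MeMgBr (1.1 equiv), THF, −78 °C; then aq. NH4Cl at −78 °C
Reagents that add atoms: methylmagnesium bromide, C[Mg]Br
Why: Grignard addition should be chemoselective for the aldehyde over the α-quaternary ketone at low temperature; the carbinol configuration is not controlled because this carbon becomes a radical in step 19.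

Step 7
Reactants: 7 3-[(tert-butyldimethylsilyl)oxy]-2-(1-hydroxyethyl)-2-methylcyclohexan-1-one
Product: 8 3-[(tert-butyldimethylsilyl)oxy]-2-methyl-2-[1-(triethylsilyloxy)ethyl]cyclohexan-1-one
Conditions: TESOTf, 2,6-lutidine, CH2Cl2, −78 °C
Reagents that add atoms: triethylsilyl trifluoromethanesulfonate, CC[Si](CC)(CC)OS(=O)(=O)C(F)(F)F
Why: Silylation under non-basic conditions blocks retro-aldol cleavage of the β-hydroxy ketone in the basic steps that follow.

Step 8
Reactants: 8 3-[(tert-butyldimethylsilyl)oxy]-2-methyl-2-[1-(triethylsilyloxy)ethyl]cyclohexan-1-one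
Product: 9 3-[(tert-butyldimethylsilyl)oxy]-2-methyl-2-[1-(triethylsilyloxy)ethyl]cyclohex-5-en-1-one
Conditions: LiN(iPr)2, THF, −78 °C; then N-tert-butylbenzenesulfinimidoyl chloride, −78 °C
Reagents that add atoms: none
Why: Ketone dehydrogenation through the lithium enolate, which can form only at C6, followed by S–C bond formation and syn-elimination, should give the C5=C6 enone.

Step 9
Reactants: 9 3-[(tert-butyldimethylsilyl)oxy]-2-methyl-2-[1-(triethylsilyloxy)ethyl]cyclohex-5-en-1-one
Product: 10 3-[(tert-butyldimethylsilyl)oxy]-6-iodo-2-methyl-2-[1-(triethylsilyloxy)ethyl]cyclohex-5-en-1-one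
Conditions: I2, pyridine, CH2Cl2, 0 → 25 °C
Reagents that add atoms: iodine, II
Why: α-Iodination of the enone by a Baylis–Hillman-type sequence (conjugate addition of pyridine, iodination of the enolate, loss of pyridine) installs the handle for cross-coupling.

Step 10
Reactants: 11 2-methyl-2-vinyloxirane (racemic)
Product: 12 (S)-2-methylbut-3-ene-1,2-diol
Conditions: Pd2(dba)3·CHCl3 (1 mol %), (1R,2R)-N,N'-bis[2-(diphenylphosphino)-1-naphthoyl]cyclohexane-1,2-diamine (3 mol %), NaHCO3, CH2Cl2/H2O, 25 °C
Reagents that add atoms: sodium hydrogencarbonate, [Na+].OC([O-])=O; water, O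
Why: Pd-catalysed dynamic kinetic asymmetric allylic substitution of Tsuji–Trost type, in which the ionized epoxide gives interconverting π-allylpalladium complexes and hydrogencarbonate is delivered to the tertiary terminus under ligand control; hydrolysis should give the (S)-diol that fixes the side-chain carbinol centre.

Step 11
Reactants: 12 (S)-2-methylbut-3-ene-1,2-diol
Product: 13 (S)-2,2,4-trimethyl-4-vinyl-1,3-dioxolane
Conditions: 2,2-dimethoxypropane, pyridinium p-toluenesulfonate (cat.), CH2Cl2, 25 °C
Reagents that add atoms: 2,2-dimethoxypropane, COC(C)(C)OC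
Why: Acetonide formation protects the primary and tertiary hydroxyls together and leaves the vinyl group as the only reactive site.

Step 12
Reactants: 10 3-[(tert-butyldimethylsilyl)oxy]-6-iodo-2-methyl-2-[1-(triethylsilyloxy)ethyl]cyclohex-5-en-1-one; 13 (S)-2,2,4-trimethyl-4-vinyl-1,3-dioxolane
Product: 15 3-[(tert-butyldimethylsilyl)oxy]-2-methyl-2-[1-(triethylsilyloxy)ethyl]-6-{2-[(4S)-2,2,4-trimethyl-1,3-dioxolan-4-yl]ethyl}cyclohex-5-en-1-one, via B-alkyl-9-BBN borane 14 (not isolated)
Conditions: 13, 9-BBN, THF, 50 °C; then 10, PdCl2(dppf) (5 mol %), Ph3As, Cs2CO3, DMF/THF/H2O, 25 °C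
Reagents that add atoms: none
Why: Anti-Markovnikov hydroboration of the vinyl group followed by B-alkyl Suzuki–Miyaura coupling with the α-iodoenone attaches the side chain to C6 without touching any stereocentre.

Step 13
Reactants: 15 3-[(tert-butyldimethylsilyl)oxy]-2-methyl-2-[1-(triethylsilyloxy)ethyl]-6-{2-[(4S)-2,2,4-trimethyl-1,3-dioxolan-4-yl]ethyl}cyclohex-5-en-1-one
Product: 17 6-allyl-3-[(tert-butyldimethylsilyl)oxy]-2,5-dimethyl-2-[1-(triethylsilyloxy)ethyl]-6-{2-[(4S)-2,2,4-trimethyl-1,3-dioxolan-4-yl]ethyl}cyclohexan-1-one (5-methyl trans to 3-silyloxy; 6-allyl trans to 5-methyl and cis to the C2 arm), via lithium enolate 16 (not isolated)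
Conditions: Me2CuLi (from CuI and MeLi), Et2O, −78 → −30 °C; then allyl bromide, HMPA, THF, −30 → 0 °C
Reagents that add atoms: lithium dimethylcuprate, [Li+].C[Cu-]C; allyl bromide, C=CCBr
Why: Cuprate conjugate addition followed by enolate alkylation, in which methyl should add axially to C5 anti to the C3 silyloxy group and the allyl halide should then attack the tetrasubstituted enolate anti to the new methyl (held pseudoaxial by A(1,2) strain with the side chain), which places allyl cis to the C2 arm and creates the quaternary C6.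

Step 14
Reactants: 17 6-allyl-3-[(tert-butyldimethylsilyl)oxy]-2,5-dimethyl-2-[1-(triethylsilyloxy)ethyl]-6-{2-[(4S)-2,2,4-trimethyl-1,3-dioxolan-4-yl]ethyl}cyclohexan-1-one
Product: 18 the corresponding 1,2,5-trimethylcyclohexan-1-ol (tertiary alcohol at C1, other substituents as in 17)
Conditions: MeLi, CeCl3, THF, −78 → 0 °C; then aq. NH4Cl
Reagents that add atoms: methyllithium, [Li]C
Why: 1,2-Addition of the small organocerium reagent to a ketone that has no α-hydrogen and therefore cannot be lost by enolization; the carbinol configuration is irrelevant.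

Step 15
Reactants: 18 tertiary alcohol
Product: 19 6-allyl-3-[(tert-butyldimethylsilyl)oxy]-2,5-dimethyl-1-methylidene-2-[1-(triethylsilyloxy)ethyl]-6-{2-[(4S)-2,2,4-trimethyl-1,3-dioxolan-4-yl]ethyl}cyclohexane
Conditions: SOCl2, pyridine, CH2Cl2, −20 → 0 °C
Reagents that add atoms: none
Why: Dehydration through the chlorosulfite by E2 elimination, where the only β-hydrogens are those of the new methyl group, so only the exocyclic methylene can form.

Step 16
Reactants: 19 exocyclic methylene compound
Product: 20 the (E)-3-(phenylsulfonyl)prop-2-en-1-yl analogue of 19 (vinyl sulfone on the C6 arm)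
Conditions: phenyl vinyl sulfone (3 equiv), second-generation Hoveyda–Grubbs catalyst (5 mol %), CH2Cl2, 40 °C
Reagents that add atoms: phenyl vinyl sulfone, C=CS(=O)(=O)c1ccccc1
Why: Olefin cross-metathesis in which only the monosubstituted allyl alkene should engage the ruthenium carbene (the 1,1-disubstituted methylene between two quaternary carbons is inert), giving the (E)-vinyl sulfone.

Step 17
Reactants: 20 vinyl sulfone
Product: 21 the 2-(1-hydroxyethyl) analogue of 20 (free secondary alcohol on the C2 arm)
Conditions: HF·pyridine, pyridine, THF, 0 °C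
Reagents that add atoms: none
Why: Fluoride-mediated desilylation should be selective for the triethylsilyl ether over the bulkier tert-butyldimethylsilyl ether and leaves the acetonide intact.

Step 18
Reactants: 21 secondary alcohol
Product: 22 the O-phenyl thiocarbonate of 21 [2-(1-(phenoxythiocarbonyloxy)ethyl) arm]
Conditions: O-phenyl chlorothionoformate, pyridine, DMAP (cat.), CH2Cl2, 25 °C
Reagents that add atoms: O-phenyl chlorothionoformate, S=C(Cl)Oc1ccccc1
Why: Acylation of the alcohol gives the thiocarbonyl derivative needed for Barton–McCombie-type C–O homolysis.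

Step 19
Reactants: 22 thiocarbonate
Product: 23 tricyclic sulfone: the target skeleton with CH–SO2Ph in place of the ketone carbon, a tert-butyldimethylsilyl ether in place of the acetate and the side chain as 2-[(4S)-2,2,4-trimethyl-1,3-dioxolan-4-yl]ethyl
Conditions: Bu3SnH (1.3 equiv, syringe pump, 8 h), AIBN (0.2 equiv), benzene (0.005 M), 80 °C
Reagents that add atoms: none
Why: This is a tandem radical cyclization (Barton–McCombie radical generation, Giese-type 6-exo-trig addition, then 6-endo-trig closure); the closest known type is the tin hydride mediated radical cascade onto vinyl sulfones. Bu3Sn• adds to the thiocarbonyl sulfur and C–O fragmentation gives the secondary radical at the CHMe carbon, which adds 6-exo-trig to the β-carbon of the vinyl sulfone (new CHMe–CH bond); the electrophilic α-sulfonyl radical then attacks the unhindered CH2 terminus of the electron-rich exocyclic methylene in a 6-endo-trig mode (new CH(SO2Ph)–CH2 bond), and the tertiary bridgehead radical takes hydrogen from Bu3SnH. The first ring can close only when both arms are axial on the same face of ring A, which the cis relationship set in step 13 secures, and only the adduct with the sulfonylmethyl carbon exo can reach the methylene, so both bridgehead configurations follow from the geometry of the cage. The CHMe configuration is set in the first closure: the methyl of the planar radical should lie on the open face next to the sp2 methylene carbon and away from the silyloxy-bearing ring carbon, which gives the required methyl syn to the sulfonyl (later ketone) bridge. The step needs the nucleophilic alkyl radical to prefer the electron-poor vinyl sulfone (polarity matching) and slow delivery of Bu3SnH at high dilution so that neither radical is reduced before it cyclizes. The sulfonyl-bearing carbon forms as an epimer mixture, which is of no consequence.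

Step 20
Reactants: 23 tricyclic sulfone
Product: 24 triol: target skeleton with CH–SO2Ph in place of the ketone carbon, free secondary hydroxyl in place of the acetate and a (3S)-3,4-dihydroxy-3-methylbutyl side chain
Conditions: 3 M aq. HCl, MeOH/THF, 40 °C
Reagents that add atoms: none
Why: Acid hydrolysis removes the acetonide and the silyl ether together; no acid-sensitive group remains in the saturated cage.

Step 21
Reactants: 24 triol
Product: 25 hydroxy aldehyde: as 24 with a (3S)-3-hydroxy-3-methyl-4-oxobutyl side chain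
Conditions: TEMPO (5 mol %), KBr, NaOCl, aq. NaHCO3, CH2Cl2, 0 °C
Reagents that add atoms: none
Why: TEMPO/NaOCl oxoammonium oxidation should be selective for the primary alcohol over the hindered secondary and the tertiary alcohol, and the quaternary α-carbon cannot epimerize.

Step 22
Reactants: 25 hydroxy aldehyde
Product: 26 as 25 with the (3S)-3-hydroxy-3-methylpent-4-en-1-yl side chain of the target
Conditions: Ph3PCH3Br, KN(SiMe3)2 (ylide, 4 equiv), THF, 0 → 25 °C
Reagents that add atoms: methylenetriphenylphosphorane, C=P(c1ccccc1)(c1ccccc1)c1ccccc1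
Why: Wittig methylenation of the aldehyde, with excess ylide covering the two hydroxyl groups; the ketone is still masked as the sulfone, so no competing carbonyl is present.

Step 23
Reactants: 26 sulfone diol
Product: 27 deacetyl target (ketone, free secondary and tertiary hydroxyls)
Conditions: n-BuLi (3.2 equiv), THF, −78 °C; then Me3SiOOSiMe3, −78 → 0 °C; aq. NH4Cl
Reagents that add atoms: bis(trimethylsilyl) peroxide, C[Si](C)(C)OO[Si](C)(C)C
Why: Oxidative desulfonylation, in which the α-sulfonyl carbanion is oxygenated by the silyl peroxide and the α-silyloxy sulfone collapses to the ketone with loss of sulfinate; the adjacent bridgehead centre cannot epimerize.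

Step 24
Reactants: 27 deacetyl target
Product: 28 CNP0281208.1 (target)
Conditions: Ac2O, pyridine, DMAP (cat.), CH2Cl2, 0 → 25 °C
Reagents that add atoms: acetic anhydride, CC(=O)OC(C)=O
Why: Acylation should occur at the secondary alcohol only, because the tertiary allylic alcohol is inert under these mild conditions.

**Compound list**

1 | 2-methylcyclohexane-1,3-dione | CC1C(=O)CCCC1=O | starting material
2 | 2-methyl-2-(prop-2-en-1-yl)cyclohexane-1,3-dione | C=CCC1(C)C(=O)CCCC1=O | intermediate
3 | (2R,3R)-3-hydroxy-2-methyl-2-(prop-2-en-1-yl)cyclohexan-1-one | O=C1CCC[C@@H](O)[C@@]1(C)CC=C | intermediate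
4 | (2R,3R)-3-[(tert-butyldimethylsilyl)oxy]-2-methyl-2-(prop-2-en-1-yl)cyclohexan-1-one | O=C1CCC[C@@H](O[Si](C)(C)C(C)(C)C)[C@@]1(C)CC=C | intermediate
5 | (2R,3R)-3-[(tert-butyldimethylsilyl)oxy]-2-methyl-2-[(E)-prop-1-en-1-yl]cyclohexan-1-one | O=C1CCC[C@@H](O[Si](C)(C)C(C)(C)C)[C@@]1(C)/C=C/C | intermediate
6 | (2S,3R)-3-[(tert-butyldimethylsilyl)oxy]-2-formyl-2-methylcyclohexan-1-one | O=C1CCC[C@@H](O[Si](C)(C)C(C)(C)C)[C@@]1(C)C=O | intermediate
7 | 3-[(tert-butyldimethylsilyl)oxy]-2-(1-hydroxyethyl)-2-methylcyclohexan-1-one (carbinol epimers) | O=C1CCC[C@@H](O[Si](C)(C)C(C)(C)C)[C@@]1(C)C(C)O | intermediate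
8 | 3-[(tert-butyldimethylsilyl)oxy]-2-methyl-2-[1-(triethylsilyloxy)ethyl]cyclohexan-1-one | O=C1CCC[C@@H](O[Si](C)(C)C(C)(C)C)[C@@]1(C)C(C)O[Si](CC)(CC)CC | intermediate
9 | 3-[(tert-butyldimethylsilyl)oxy]-2-methyl-2-[1-(triethylsilyloxy)ethyl]cyclohex-5-en-1-one | O=C1C=CC[C@@H](O[Si](C)(C)C(C)(C)C)[C@@]1(C)C(C)O[Si](CC)(CC)CC | intermediate
10 | 3-[(tert-butyldimethylsilyl)oxy]-6-iodo-2-methyl-2-[1-(triethylsilyloxy)ethyl]cyclohex-5-en-1-one | O=C1C(I)=CC[C@@H](O[Si](C)(C)C(C)(C)C)[C@@]1(C)C(C)O[Si](CC)(CC)CC | intermediate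
11 | 2-methyl-2-vinyloxirane (racemic) | CC1(C=C)CO1 | starting material
12 | (S)-2-methylbut-3-ene-1,2-diol | OC[C@@](C)(O)C=C | intermediate
13 | (S)-2,2,4-trimethyl-4-vinyl-1,3-dioxolane | CC1(C)OC[C@@](C)(O1)C=C | intermediate
14 | 9-{2-[(4S)-2,2,4-trimethyl-1,3-dioxolan-4-yl]ethyl}-9-borabicyclo[3.3.1]nonane | CC1(C)OC[C@@](C)(O1)CCB1C2CCCC1CCC2 | intermediate
15 | 3-[(tert-butyldimethylsilyl)oxy]-2-methyl-2-[1-(triethylsilyloxy)ethyl]-6-{2-[(4S)-2,2,4-trimethyl-1,3-dioxolan-4-yl]ethyl}cyclohex-5-en-1-one | CC1(C)OC[C@@](C)(O1)CCC1=CC[C@@H](O[Si](C)(C)C(C)(C)C)[C@@](C)(C(C)O[Si](CC)(CC)CC)C1=O | intermediate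
16 | lithium enolate of the 5-methyl ketone (C1=C6 enolate, 5-methyl trans to 3-silyloxy) | CC1(C)OC[C@@](C)(O1)CCC1=C(O[Li])[C@](C)(C(C)O[Si](CC)(CC)CC)[C@H](O[Si](C)(C)C(C)(C)C)C[C@H]1C | intermediate
17 | 6-allyl-3-[(tert-butyldimethylsilyl)oxy]-2,5-dimethyl-2-[1-(triethylsilyloxy)ethyl]-6-{2-[(4S)-2,2,4-trimethyl-1,3-dioxolan-4-yl]ethyl}cyclohexan-1-one | CC1(C)OC[C@@](C)(O1)CC[C@@]1(CC=C)C(=O)[C@](C)(C(C)O[Si](CC)(CC)CC)[C@H](O[Si](C)(C)C(C)(C)C)C[C@H]1C | intermediate
18 | tertiary alcohol from methyl addition to C1 of 17 | CC1(C)OC[C@@](C)(O1)CC[C@@]1(CC=C)C(C)(O)[C@](C)(C(C)O[Si](CC)(CC)CC)[C@H](O[Si](C)(C)C(C)(C)C)C[C@H]1C | intermediate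
19 | 1-methylidene analogue of 17 | CC1(C)OC[C@@](C)(O1)CC[C@@]1(CC=C)C(=C)[C@](C)(C(C)O[Si](CC)(CC)CC)[C@H](O[Si](C)(C)C(C)(C)C)C[C@H]1C | intermediate
20 | (E)-vinyl sulfone from 19 | CC1(C)OC[C@@](C)(O1)CC[C@@]1(C/C=C/S(=O)(=O)c2ccccc2)C(=C)[C@](C)(C(C)O[Si](CC)(CC)CC)[C@H](O[Si](C)(C)C(C)(C)C)C[C@H]1C | intermediate
21 | secondary alcohol from 20 | CC1(C)OC[C@@](C)(O1)CC[C@@]1(C/C=C/S(=O)(=O)c2ccccc2)C(=C)[C@](C)(C(C)O)[C@H](O[Si](C)(C)C(C)(C)C)C[C@H]1C | intermediate
22 | O-phenyl thiocarbonate of 21 | CC1(C)OC[C@@](C)(O1)CC[C@@]1(C/C=C/S(=O)(=O)c2ccccc2)C(=C)[C@](C)(C(C)OC(=S)Oc2ccccc2)[C@H](O[Si](C)(C)C(C)(C)C)C[C@H]1C | intermediate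
23 | tricyclic sulfone (silyl ether, acetonide) | CC1(C)OC[C@@](C)(O1)CC[C@@]12C[C@H]3C(S(=O)(=O)c4ccccc4)C[C@@H]1[C@](C)([C@@H]3C)[C@H](O[Si](C)(C)C(C)(C)C)C[C@H]2C | intermediate
24 | tricyclic sulfone triol | OC[C@@](C)(O)CC[C@@]12C[C@H]3C(S(=O)(=O)c4ccccc4)C[C@@H]1[C@](C)([C@@H]3C)[C@H](O)C[C@H]2C | intermediate
25 | tricyclic sulfone hydroxy aldehyde | O=C[C@@](C)(O)CC[C@@]12C[C@H]3C(S(=O)(=O)c4ccccc4)C[C@@H]1[C@](C)([C@@H]3C)[C@H](O)C[C@H]2C | intermediate
26 | tricyclic sulfone with the vinyl carbinol side chain | C=C[C@@](C)(O)CC[C@@]12C[C@H]3C(S(=O)(=O)c4ccccc4)C[C@@H]1[C@](C)([C@@H]3C)[C@H](O)C[C@H]2C | intermediate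
27 | deacetyl target | C=C[C@@](C)(O)CC[C@@]12C[C@H]3C(=O)C[C@@H]1[C@](C)([C@@H]3C)[C@H](O)C[C@H]2C | intermediate
28 | CNP0281208.1 | C=C[C@@](C)(O)CC[C@@]12C[C@H]3C(=O)C[C@@H]1[C@](C)([C@@H]3C)[C@H](OC(C)=O)C[C@H]2C | target

**Step count**

Total steps: 24. Longest linear sequence: 22 steps (steps 1–9 and 12–24).

**Steps most likely to fail**

1. Step 19. Hydrogen transfer from Bu3SnH to the α-sulfonyl radical may outrun the 6-endo closure, so the cascade stops after the first ring; closure of the first ring with the methyl on the hindered face is the second risk. Fallback: the two bonds are made in separate operations, the second without any hydride donor. Setting out from 22, Bu3SnH is added in one portion (0.05 M, AIBN, benzene, 80 °C) to give on purpose the monocyclized bicyclo[3.3.1]nonane sulfone F1. Deprotonation with LiN(iPr)2 and quenching with I2 gives the α-iodo sulfone F2. Iodine atom transfer cyclization ((Bu3Sn)2 cat., hν, benzene, 80 °C) closes the second ring, and the bridgehead radical takes iodine to give the bridgehead iodide F3. Reduction with Bu3SnH/AIBN returns to the route at 23.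

2. Step 13. The allyl group may go to oxygen or to the enolate face syn to the new methyl, because the required approach is 1,3-related to the axial C2 arm. Fallback: catalyst-controlled inner-sphere allylation. Setting out from 15, Me2CuLi addition is followed by trapping with allyl chloroformate to give the allyl enol carbonate F4. Pd-catalysed decarboxylative allylic alkylation (Pd2(dba)3, the t-BuPHOX antipode matched to the required face, toluene, 30 °C) then forms the quaternary carbon and returns to the route at 17.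

3. Step 14. The methyl nucleophile may fail to add to a carbonyl flanked by two quaternary carbons (and the dehydration of step 15 may be accompanied by skeletal rearrangement). Fallback: the methylene and the quaternary C6 are made together by a sigmatropic shift, so that no addition to the ketone is needed. Setting out from 15, Me2CuLi addition and trapping with N-(5-chloropyridin-2-yl)bis(trifluoromethanesulfonimide) give the enol triflate F5. Stille coupling with Bu3SnCH2OH (Pd(PPh3)4, LiCl, dioxane, 100 °C) gives the allylic alcohol F6. Johnson–Claisen rearrangement (MeC(OEt)3, propanoic acid cat., 140 °C) should deliver the acetate arm to C6 anti to the 5-methyl and create the exocyclic methylene, giving the ethyl ester F7. Reduction with iBu2AlH (−78 °C) gives the aldehyde F8, and Horner–Wadsworth–Emmons olefination with diethyl (phenylsulfonyl)methylphosphonate (NaH, THF) returns to the route at 20.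

**Further compounds**

F1 | step 19 | monocyclized bicyclo[3.3.1]nonane sulfone (phenylsulfonylmethyl on the new ring, exocyclic methylene retained) | CC1(C)OC[C@@](C)(O1)CC[C@@]12C[C@@H](CS(=O)(=O)c3ccccc3)[C@@H](C)[C@@](C)(C1=C)[C@H](O[Si](C)(C)C(C)(C)C)C[C@H]2C
F2 | step 19 | α-iodo sulfone of F1 | CC1(C)OC[C@@](C)(O1)CC[C@@]12C[C@@H](C(I)S(=O)(=O)c3ccccc3)[C@@H](C)[C@@](C)(C1=C)[C@H](O[Si](C)(C)C(C)(C)C)C[C@H]2C
F3 | step 19 | bridgehead iodide of 23 | CC1(C)OC[C@@](C)(O1)CC[C@@]12C[C@H]3C(S(=O)(=O)c4ccccc4)C[C@]1(I)[C@](C)([C@@H]3C)[C@H](O[Si](C)(C)C(C)(C)C)C[C@H]2C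
F4 | step 13 | allyl enol carbonate of the 5-methyl ketone | CC1(C)OC[C@@](C)(O1)CCC1=C(OC(=O)OCC=C)[C@](C)(C(C)O[Si](CC)(CC)CC)[C@H](O[Si](C)(C)C(C)(C)C)C[C@H]1C
F5 | step 14 | enol triflate of the 5-methyl ketone | CC1(C)OC[C@@](C)(O1)CCC1=C(OS(=O)(=O)C(F)(F)F)[C@](C)(C(C)O[Si](CC)(CC)CC)[C@H](O[Si](C)(C)C(C)(C)C)C[C@H]1C
F6 | step 14 | allylic alcohol (hydroxymethyl on C1, C1=C6 alkene) | CC1(C)OC[C@@](C)(O1)CCC1=C(CO)[C@](C)(C(C)O[Si](CC)(CC)CC)[C@H](O[Si](C)(C)C(C)(C)C)C[C@H]1C
F7 | step 14 | ethyl ester (ethoxycarbonylmethyl on C6, 1-methylidene) | CC1(C)OC[C@@](C)(O1)CC[C@@]1(CC(=O)OCC)C(=C)[C@](C)(C(C)O[Si](CC)(CC)CC)[C@H](O[Si](C)(C)C(C)(C)C)C[C@H]1C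
F8 | step 14 | aldehyde (2-oxoethyl on C6, 1-methylidene) | CC1(C)OC[C@@](C)(O1)CC[C@@]1(CC=O)C(=C)[C@](C)(C(C)O[Si](CC)(CC)CC)[C@H](O[Si](C)(C)C(C)(C)C)C[C@H]1C
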